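**Assessment of a direct plan**

A direct plan would attach the C5 unit to methyl (E)-4-hydroxycinnamate A1 by O-alkylation with a tertiary propargylic chloride to ether A2, semihydrogenation to the 1,1-dimethylallyl ether A3 and thermal aromatic Claisen rearrangement to methyl (E)-4-hydroxy-3-(3-methylbut-2-enyl)cinnamate A4. It would close with a carbodiimide/DMAP esterification of A4 with (S)-3-acetoxybutanoic acid A5. Its weakest steps would be:
- The semihydrogenation of the alkyne: it only adjusts an oxidation level inside a three-step detour for one C–C bond, and over-reduction of the new vinyl group or of the enoate would be held back only by stopping the hydrogen uptake.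
- The thermal [3,3] shift near 160 °C: the tertiary allyl aryl ether could ionise and lose isoprene, the freed ortho-prenylphenol could close to a 2,2-dimethylchroman, and the acrylate could polymerise, all on the main material stream.
- The final esterification: it would spend both advanced fragments at once through an activated β-acetoxy acyl species, where DMAP could trigger E1cB loss of acetic acid to the crotonate and so erase the (S) centre. This is the step one would least like to run on late material.

No stereocentre would be left to chance, since the (S) centre is bought, but it would have to survive that last coupling. The one ring closure left to chance would be the unwanted chroman formation.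

**Plan of the new route**

Atom labels: ring C1 (acrylate), C3 (prenyl), C4 (acyloxy); prenyl C1''H2–C2''H=C3''(CH3)2; acyl chain C1'–C4'.
- Bonds cut: the acrylate Cα=Cβ bond (Wittig, last), the C2''=C3'' bond of the prenyl group (cross-metathesis of an allyl group, key step) and the C4–O–C1' acyl bond (made first). The C3–C1'' bond is bought in 3-allyl-4-hydroxybenzaldehyde.
- Rings: the benzene ring is the only ring and is present from the first ring-bearing step; no ring is formed or opened.
- Feature behind the key step: C3'' carries two identical methyl groups, so C2''=C3'' has no geometry and can be made by alkylidene exchange on the monosubstituted allyl alkene, the only alkene present at that stage.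
- Why the weak steps vanish: there is no alkyne, no semihydrogenation and no thermal rearrangement. The ester is made at the outset from a bought phenol and a one-step acid chloride, and every later step is base-free at room temperature.
- With O4 acylated before the prenyl group exists, closure to a 2,2-dimethylchroman is excluded; only O–H and acyl bonds near the bought (S) centre are ever changed.

Key step: step 3

Assumption: 3-allyl-4-hydroxybenzaldehyde and (S)-3-hydroxybutanoic acid are taken as catalogue compounds.

**Route**

Step 1
Reactants: 1 (S)-3-hydroxybutanoic acid
Product: 3 (S)-3-acetoxybutanoyl chloride, via (S)-3-acetoxybutanoic acid 2 (not isolated)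
Conditions: AcCl (neat, excess), 0 °C to rt; evaporation; then (COCl)2, DMF (cat.), CH2Cl2, 0 °C to rt; evaporation, crude 3 used directly
Reagents that add atoms: acetyl chloride, CC(=O)Cl; oxalyl chloride, O=C(Cl)C(=O)Cl
Why: O-acetylation of the secondary alcohol by acetyl chloride followed by conversion of the carboxyl group into the acid chloride (the two-stage sequence long used for O-acetylmandelic and O-acetyllactic acid chlorides) changes only O–H and acyl C–O bonds, so the bought (S) centre at C3' is retained, and the absence of base and of heating should keep loss of acetic acid to crotonyl chloride slow.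

Step 2
Reactants: 4 3-allyl-4-hydroxybenzaldehyde; 3 (S)-3-acetoxybutanoyl chloride
Product: 5 2-allyl-4-formylphenyl (3S)-3-acetoxybutanoate
Conditions: pyridine (1.5 equiv), CH2Cl2, −20 to 0 °C; cold dilute aq. citric acid wash
Reagents that add atoms: none
Why: Acylation of a phenol with an acyl chloride in the presence of pyridine (Einhorn acylation) exchanges only the acyl C–Cl bond, so the (S) centre is untouched, the weak base and low temperature are chosen to keep dehydrochlorination to a ketene and E1cB loss of acetate slow, and the sensitive ester is thereby formed on the cheapest material of the route.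

Step 3
Reactants: 5 2-allyl-4-formylphenyl (3S)-3-acetoxybutanoate
Product: 6 4-formyl-2-(3-methylbut-2-enyl)phenyl (3S)-3-acetoxybutanoate
Conditions: second-generation Grubbs catalyst (H2IMes)(PCy3)Cl2Ru=CHPh (3 mol %), 2-methylbut-2-ene/CH2Cl2 (1:1), 1,4-benzoquinone (10 mol %), rt, closed flask
Reagents that add atoms: 2-methylbut-2-ene, CC=C(C)C
Why: Olefin cross-metathesis by the Chauvin mechanism: 2-methylbut-2-ene converts the ruthenium benzylidene into isopropylidene and ethylidene carbenes, which add [2+2] to the terminal allyl alkene of 5 and cyclorevert to place the C3''(CH3)2 terminus on C2'', the displaced CH2 leaving as propene. The closest known reaction type is the conversion of allylarenes, ortho-allylphenol derivatives included, into prenylarenes with 2-methylbut-2-ene and this catalyst. No ring is closed and no stereocentre is made; because C3'' carries two identical methyl groups the new alkene has no geometry to control, and the (S) centre in the acyl chain is remote and untouched. The selectivity needed is chemoselectivity and positional fidelity: the monosubstituted alkene is the only olefin of 5, the aldehyde and both esters are inert to the carbene, and since trisubstituted alkenes exchange far more slowly than mono- and disubstituted ones the large excess of 2-methylbut-2-ene should funnel the material into the prenyl compound. 1,4-Benzoquinone is added to intercept ruthenium hydrides so that the allyl double bond does not migrate into conjugation with the ring. Because O4 was acylated in step 2, the prenyl group never stands beside a free ortho-hydroxyl and cannot close to a 2,2-dimethylchroman.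

Step 4
Reactants: 6 4-formyl-2-(3-methylbut-2-enyl)phenyl (3S)-3-acetoxybutanoate; 7 methyl (triphenylphosphoranylidene)acetate
Product: 9 methyl (E)-3-[4-[(3S)-3-acetoxybutanoyl]oxy-3-(3-methylbut-2-enyl)phenyl]prop-2-enoate (target CNP0290147.1), via oxaphosphetane 8 (not isolated)
Conditions: CH2Cl2, rt; chromatography
Reagents that add atoms: none
Why: Wittig olefination with a stabilised ylide: [2+2] addition of 7 to the aryl aldehyde should give oxaphosphetane 8 mainly with the ester and aryl groups trans, and syn-cycloreversion with loss of triphenylphosphine oxide should then give mainly the (E)-enoate, without added base and at room temperature, the aldehyde being far more electrophilic towards the ylide than the aryl ester while the prenyl group and the (S) centre are spectators.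

**Compound list**

1 | (S)-3-hydroxybutanoic acid | OC(=O)C[C@H](C)O | starting material
2 | (S)-3-acetoxybutanoic acid | OC(=O)C[C@H](C)OC(C)=O | intermediate
3 | (S)-3-acetoxybutanoyl chloride | ClC(=O)C[C@H](C)OC(C)=O | intermediate
4 | 3-allyl-4-hydroxybenzaldehyde | O=Cc1ccc(O)c(CC=C)c1 | starting material
5 | 2-allyl-4-formylphenyl (3S)-3-acetoxybutanoate | O=Cc1ccc(OC(=O)C[C@H](C)OC(C)=O)c(CC=C)c1 | intermediate
6 | 4-formyl-2-(3-methylbut-2-enyl)phenyl (3S)-3-acetoxybutanoate | O=Cc1ccc(OC(=O)C[C@H](C)OC(C)=O)c(CC=C(C)C)c1 | intermediate
7 | methyl (triphenylphosphoranylidene)acetate | COC(=O)C=P(c1ccccc1)(c1ccccc1)c1ccccc1 | starting material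
8 | oxaphosphetane from 6 and 7 (2,2,2-triphenyl-1,2-oxaphosphetane with the aryl group on C4 and CO2Me on C3, ring centres not defined) | COC(=O)C2C(OP2(c3ccccc3)(c3ccccc3)c3ccccc3)c1ccc(OC(=O)C[C@H](C)OC(C)=O)c(CC=C(C)C)c1 | intermediate
9 | methyl (E)-3-[4-[(3S)-3-acetoxybutanoyl]oxy-3-(3-methylbut-2-enyl)phenyl]prop-2-enoate | COC(=O)/C=C/c1ccc(OC(=O)C[C@H](C)OC(C)=O)c(CC=C(C)C)c1 | target

**Count and risks**

Total step count: 4. Longest linear sequence: 4 steps (1 → 3 → 5 → 6 → 9).

Steps most likely to fail:

1. Step 3 (cross-metathesis). What may go wrong: migration of the allyl double bond into conjugation with the ring under the action of ruthenium hydrides, transfer of an ethylidene in place of an isopropylidene unit without further exchange, or slowing of the catalyst by chelation of the ortho ester carbonyl. Fallback, setting out from 3 and returning at 6: the aryl–C1'' bond would be made by cross-coupling instead. The bought 3-bromo-4-hydroxybenzaldehyde F1 would be acylated with 3 as in step 2 to 2-bromo-4-formylphenyl (3S)-3-acetoxybutanoate F2. F2 would then be coupled with tributyl(3-methylbut-2-enyl)stannane under base-free Stille conditions (Pd(PPh3)4, zerovalent palladium, DMF, 80 °C). Reductive elimination at the less substituted allyl terminus should give the linear prenyl compound 6.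

2. Step 2 (acylation). What may go wrong: loss of acetic acid from the activated acyl species, through a ketene or by E1cB, before or after acyl transfer; this would give the crotonate ester and erase the stereocentre. Fallback, setting out from 1 and 4 and returning at 5: the acetate would be introduced only after the ester exists.
   - 1 would be silylated on both oxygens (TBSCl, imidazole, DMF) to tert-butyldimethylsilyl (S)-3-(tert-butyldimethylsilyloxy)butanoate F3.
   - The silyl ester would be cleaved (K2CO3, aq. MeOH, then pH 4) to (S)-3-(tert-butyldimethylsilyloxy)butanoic acid F4.
   - F4 would be coupled with 4 (DIC, DMAP cat., CH2Cl2, 0 °C) to 2-allyl-4-formylphenyl (3S)-3-(tert-butyldimethylsilyloxy)butanoate F5. A silyloxy group is a poor leaving group, so the activated acyl species should not eliminate.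
   - The silyl ether would be removed (HF·pyridine, THF, 0 °C) to 2-allyl-4-formylphenyl (3S)-3-hydroxybutanoate F6.
   - F6 would be acetylated (Ac2O, pyridine, 0 °C) to 5.

3. Step 4 (Wittig olefination). What may go wrong: incomplete (E)-selectivity, or acyl transfer from the activated aryl ester to the ylide. Fallback, setting out from 4, 7 and 3 and returning at 9: the olefination would be run before the ester exists.
   - The free phenol 4 would be treated with 7 (toluene, 80 °C) to give methyl (E)-3-(3-allyl-4-hydroxyphenyl)prop-2-enoate F7, which as a phenol could be freed of the (Z)-isomer by crystallisation.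
   - F7 would be acylated with 3 as in step 2 to methyl (E)-3-[3-allyl-4-[(3S)-3-acetoxybutanoyl]oxyphenyl]prop-2-enoate F8.
   - Cross-metathesis of F8 with 2-methylbut-2-ene as in step 3 would then deliver 9 as the last step; the conjugated, electron-poor enoate should exchange much more slowly than the allyl group.

**Further compounds**

F1 | step 3 | 3-bromo-4-hydroxybenzaldehyde (bought) | O=Cc1ccc(O)c(Br)c1
F2 | step 3 | 2-bromo-4-formylphenyl (3S)-3-acetoxybutanoate | O=Cc1ccc(OC(=O)C[C@H](C)OC(C)=O)c(Br)c1
F3 | step 2 | tert-butyldimethylsilyl (S)-3-(tert-butyldimethylsilyloxy)butanoate | CC(C)(C)[Si](C)(C)OC(=O)C[C@H](C)O[Si](C)(C)C(C)(C)C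
F4 | step 2 | (S)-3-(tert-butyldimethylsilyloxy)butanoic acid | OC(=O)C[C@H](C)O[Si](C)(C)C(C)(C)C
F5 | step 2 | 2-allyl-4-formylphenyl (3S)-3-(tert-butyldimethylsilyloxy)butanoate | O=Cc1ccc(OC(=O)C[C@H](C)O[Si](C)(C)C(C)(C)C)c(CC=C)c1
F6 | step 2 | 2-allyl-4-formylphenyl (3S)-3-hydroxybutanoate | O=Cc1ccc(OC(=O)C[C@H](C)O)c(CC=C)c1
F7 | step 4 | methyl (E)-3-(3-allyl-4-hydroxyphenyl)prop-2-enoate | COC(=O)/C=C/c1ccc(O)c(CC=C)c1
F8 | step 4 | methyl (E)-3-[3-allyl-4-[(3S)-3-acetoxybutanoyl]oxyphenyl]prop-2-enoate | COC(=O)/C=C/c1ccc(OC(=O)C[C@H](C)OC(C)=O)c(CC=C)c1
A1 | direct plan | methyl (E)-4-hydroxycinnamate | COC(=O)/C=C/c1ccc(O)cc1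
A2 | direct plan | methyl (E)-4-(2-methylbut-3-yn-2-yloxy)cinnamate | COC(=O)/C=C/c1ccc(OC(C)(C)C#C)cc1
A3 | direct plan | methyl (E)-4-(2-methylbut-3-en-2-yloxy)cinnamate | COC(=O)/C=C/c1ccc(OC(C)(C)C=C)cc1
A4 | direct plan | methyl (E)-4-hydroxy-3-(3-methylbut-2-enyl)cinnamate | COC(=O)/C=C/c1ccc(O)c(CC=C(C)C)c1
A5 | direct plan | (S)-3-acetoxybutanoic acid (identical with 2) | OC(=O)C[C@H](C)OC(C)=O
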